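The target is cut at its biaryl bond, C7–C5′ in calamenene numbering: both halves are the same phenol, (1S,4R)-8-hydroxycalamenene, joined through C7 of one aromatic ring (ortho to the C8 hydroxyl, next to the C6 methyl) and C5′ of the other (para to its hydroxyl, peri to the isopropyl-bearing C4′). One aerobic, chromium-salen-catalysed ortho–para phenol coupling therefore dimerises a single monomer and finishes the synthesis. The monomer hides a p-menthane: its saturated ring with the trans methyl and isopropyl groups is (+)-menthone, onto whose C1 and C6 the phenol ring is annulated by aldol addition, methallyl addition, ring-closing metathesis and oxidation–dehydration.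

Key step: step 6

Remarks on the chemistry:
- The biaryl axis carries four ortho substituents and should be configurationally stable, but its sense is not specified in the structure. The route fixes the constitution and the four stereocentres, and either atropisomer is taken as the target.
- Numbering of each half: C1 = CH(CH3), C4 = CH(iPr), C4a/C8a ring fusion, C5 (H), C6 (CH3), C7 (H), C8 (OH); primes mark the para-linked half. For compounds 2–8 the text uses menthone numbering: C1 carbonyl, C2 isopropyl, C5 methyl, C6 methylene.
- (+)-Menthone (2R,5S) maps onto the required (1S,4R) monomer; the common (−)-series would give the enantiomer.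

Step 1
Reactants: 1 (1S,2R,5S)-(+)-menthol
Product: 2 (2R,5S)-(+)-menthone
Conditions: NaOCl (aq.), AcOH, 0 °C to 20 °C
Reagents that add atoms: none
Why: Hypochlorite (hypochlorous acid) oxidation of a secondary alcohol to the ketone; no stereocentre is formed, and short cold contact should keep the now enolisable menthone C2 trans, so both stereocentres of each half of the target are bought here.

Step 2
Reactants: 2 (2R,5S)-(+)-menthone; 3 acrolein
Product: 5 (2S,3S,6R)-2-(1-hydroxyprop-2-en-1-yl)-3-methyl-6-(propan-2-yl)cyclohexan-1-one (both carbinol epimers), via lithium enolate 4 (not isolated)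
Conditions: LiN(iPr)2, THF, −78 °C; acrolein, −78 °C; aq. NH4Cl
Reagents that add atoms: acrolein, C=CC=O
Why: Kinetic deprotonation at the unhindered menthone C6 methylene (not at C2–H) followed by aldol addition of the lithium enolate to the aldehyde carbon of acrolein; the side chain should enter trans to the neighbouring C5 methyl, and the uncontrolled carbinol centre does not matter because it becomes aromatic C8.

Step 3
Reactants: 5 aldol adduct; 6 2-methylallylmagnesium chloride
Product: 7 (2S,3S,6R)-2-(1-hydroxyprop-2-en-1-yl)-3-methyl-1-(2-methylprop-2-en-1-yl)-6-(propan-2-yl)cyclohexan-1-ol (epimers at C1 and at the side-chain carbinol)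
Conditions: CH2=C(CH3)CH2MgCl (3 equiv), THF, −78 °C to 0 °C; aq. NH4Cl
Reagents that add atoms: 2-methylallylmagnesium chloride, CC(=C)C[Mg]Cl
Why: Grignard 1,2-addition of an allylic magnesium reagent, which reaches even α,α′-branched ketones through a cyclic transition state after the first equivalent has formed the chelating alkoxide; the new tertiary carbinol (future C4a) needs no control, and the isopropyl-bearing carbon is no longer enolisable from here on.

Step 4
Reactants: 7 diene diol
Product: 8 (5R,8S,8aS)-3,8-dimethyl-5-(propan-2-yl)-1,4,4a,5,6,7,8,8a-octahydronaphthalene-1,4a-diol (epimers at C1 and C4a of the naphthalene numbering)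
Conditions: second-generation Grubbs catalyst (H2IMes)(PCy3)Cl2Ru=CHPh (5 mol %), CH2Cl2 (0.01 M), 40 °C
Reagents that add atoms: none
Why: Ring-closing olefin metathesis of the vinyl carbinol onto the 1,1-disubstituted methallyl alkene closes the six-membered ring with the trisubstituted C6=C7 alkene and is driven by loss of ethylene; no stereocentre is affected.

Step 5
Reactants: 8 cyclohexene diol
Product: 10 (5R,8S)-3,8-dimethyl-5-(propan-2-yl)-5,6,7,8-tetrahydronaphthalen-1-ol, that is (1S,4R)-8-hydroxycalamenene, via hydroxy enone 9 (not isolated)
Conditions: Dess–Martin periodinane, pyridine, CH2Cl2, 0 °C; aq. Na2S2O3 wash; then TsOH·H2O (cat.), CH2Cl2, 20 °C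
Reagents that add atoms: none
Why: Dess–Martin oxidation touches only the secondary allylic alcohol, and the β-hydroxy enone then dehydrates through its enol toward C8a (E1cB-type, away from C4) to a cross-conjugated cyclohexadienone whose C5 methylene tautomerises irreversibly to the phenol (dehydrative aromatisation); C1 and C4 are untouched.

Step 6
Reactants: 10 (1S,4R)-8-hydroxycalamenene (two molecules)
Product: 12 (5R,8S)-2-[(5S,8R)-4-hydroxy-2,5-dimethyl-8-(propan-2-yl)-5,6,7,8-tetrahydronaphthalen-1-yl]-3,8-dimethyl-5-(propan-2-yl)-5,6,7,8-tetrahydronaphthalen-1-ol, via bis-cyclohexadienone tautomer 11 (not isolated)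
Conditions: Cr(salen)Cl (10 mol %; salen = dianion of (R,R)-N,N′-bis(3,5-di-tert-butylsalicylidene)cyclohexane-1,2-diamine), O2 (1 atm), ClCH2CH2Cl, 80 °C, stopped at partial conversion, 10 recycled
Reagents that add atoms: none
Why: The trivalent chromium salen is oxidised by O2 to a high-valent oxo species that binds one molecule of 10 as a phenoxide, and this electrophilic, metal-bound phenoxyl is attacked by the free second molecule of 10, after which the dienone tautomer 11 rearomatises and O2 regenerates the catalyst. The closest known reaction type is the aerobic metal-salen-catalysed oxidative coupling of alkylphenols, which can deliver ortho–para-linked biphenols from phenols that have both sites open. No ring is closed and no stereocentre is formed; the only new stereo element is the tetra-ortho-substituted C7–C5′ axis, which the neighbouring C4′ isopropyl group and the chiral ligand should bias. The step needs C7–C5′ selectivity over C7–C7′, C5–C5′ and C–O coupling: in the bound partner the ortho carbon C7′ lies under the ligand, so only the remote para carbon C5′ is exposed, while in the free partner the para carbon C5 is shielded by the C6 methyl and the peri C4 substituent, and C7, the only open ortho site and next to the hydrogen-bonding OH, is the accessible nucleophilic position. A C5–C5′ union would have to join two peri-shielded carbons, and a C7–C7′ union would require attack at the ligand-shielded ortho carbon of the bound partner. Over-oxidation of the more electron-rich biphenol is limited by stopping at partial conversion and recycling 10.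

Compound list

1 | (1S,2R,5S)-(+)-menthol | C[C@H]1CC[C@H](C(C)C)[C@@H](O)C1 | starting material
2 | (2R,5S)-(+)-menthone, (2R,5S)-5-methyl-2-(propan-2-yl)cyclohexan-1-one | C[C@H]1CC[C@H](C(C)C)C(=O)C1 | intermediate
3 | acrolein | C=CC=O | starting material
4 | lithium (3S,6R)-3-methyl-6-(propan-2-yl)cyclohex-1-en-1-olate (kinetic enolate of 2) | C[C@H]1CC[C@H](C(C)C)C(O[Li])=C1 | intermediate (not isolated)
5 | (2S,3S,6R)-2-(1-hydroxyprop-2-en-1-yl)-3-methyl-6-(propan-2-yl)cyclohexan-1-one, side chain trans to the adjacent methyl, carbinol epimers | C[C@H]1CC[C@H](C(C)C)C(=O)[C@@H]1C(O)C=C | intermediate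
6 | 2-methylallylmagnesium chloride | CC(=C)C[Mg]Cl | starting material
7 | (2S,3S,6R)-2-(1-hydroxyprop-2-en-1-yl)-3-methyl-1-(2-methylprop-2-en-1-yl)-6-(propan-2-yl)cyclohexan-1-ol, epimers at C1 and at the side-chain carbinol | C[C@H]1CC[C@H](C(C)C)C(O)(CC(C)=C)[C@@H]1C(O)C=C | intermediate
8 | (5R,8S,8aS)-3,8-dimethyl-5-(propan-2-yl)-1,4,4a,5,6,7,8,8a-octahydronaphthalene-1,4a-diol, epimers at C1 and C4a | C[C@H]1CC[C@H](C(C)C)C2(O)CC(C)=CC(O)[C@H]12 | intermediate
9 | 4a-hydroxy-3,8-dimethyl-5-(propan-2-yl)-4a,5,6,7,8,8a-hexahydronaphthalen-1(4H)-one, menthane stereocentres as in 8 | C[C@H]1CC[C@H](C(C)C)C2(O)CC(C)=CC(=O)[C@H]12 | intermediate (not isolated)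
10 | (5R,8S)-3,8-dimethyl-5-(propan-2-yl)-5,6,7,8-tetrahydronaphthalen-1-ol, (1S,4R)-8-hydroxycalamenene (trans) | Cc1cc2c(c(O)c1)[C@@H](C)CC[C@@H]2C(C)C | intermediate
11 | C7–C5′-linked bis-cyclohexadienone (2,4-dienone in the ortho-linked half, 2,5-dienone in the para-linked half; C7 and C5′ are sp3 CH of unspecified configuration) | CC1=CC2=C(C(=O)C1C1C(C)=CC(=O)C3=C1[C@@H](C(C)C)CC[C@@H]3C)[C@@H](C)CC[C@@H]2C(C)C | intermediate (not isolated)
12 | (5R,8S)-2-[(5S,8R)-4-hydroxy-2,5-dimethyl-8-(propan-2-yl)-5,6,7,8-tetrahydronaphthalen-1-yl]-3,8-dimethyl-5-(propan-2-yl)-5,6,7,8-tetrahydronaphthalen-1-ol, the 7,5′-linked dimer of (1S,4R)-8-hydroxycalamenene | Cc1cc2c(c(O)c1-c1c(C)cc(O)c3c1[C@@H](C(C)C)CC[C@@H]3C)[C@@H](C)CC[C@@H]2C(C)C | target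

Total step count: 6. Longest linear sequence: 6 steps, from (+)-menthol 1 to 12; the sequence is linear and the monomer 10 is used twice in the last step.

Steps most likely to fail

Step 6 (key step). What may go wrong: coupling through the wrong pair of positions (C7–C7′ or C5–C5′), carbon–oxygen coupling, or further oxidation and oligomerisation of the electron-rich biphenol once it has formed. The fallback sets out from 10 and comes back at 12 by a regiochemically fixed cross-coupling. Compound 10 is converted into its methoxymethyl ether F1 (NaH, MOMCl, THF, 0 °C). One portion of F1 is brominated at C5, para to the ether oxygen (N-bromosuccinimide, MeCN, 0 °C), to give the 5-bromo methoxymethyl ether F2. A second portion of F1 is lithiated at C7, the only position ortho to the OMOM group (sec-BuLi, TMEDA, THF, −78 °C), transmetalated with ZnCl2 and joined to F2 in a Negishi coupling (Pd(OAc)2, SPhos, THF, 65 °C), which should give the bis(methoxymethyl) ether of the target F3. HCl in MeOH at 50 °C then releases 12.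

Step 3. What may go wrong: retro-aldol fragmentation of the magnesium aldolate, or enolisation of the hindered ketone in place of addition. The fallback sets out from 5 and comes back at 7 and removes the alkoxide by design. The carbinol of 5 is capped as the tert-butyldimethylsilyl ether F4 (TBSCl, imidazole, DMF). The weakly basic organocerium reagent made from 2-methylallylmagnesium chloride and CeCl3 (THF, −78 °C) is then added to the ketone to give the silyl ether of the tertiary alcohol F5, and Bu4NF in THF should return 7.

Step 5. What may go wrong: the hydroxy enone aromatises while the periodinane is still present and the new phenol is oxidised further, or elimination stalls at the hydroxy enone. The fallback sets out from 7 and comes back at 10 by reversing the order of oxidation and ring closure. Compound 7 is oxidised before ring closure (Dess–Martin periodinane, pyridine, CH2Cl2, 0 °C) to the vinyl ketone F6. Ring-closing metathesis of F6 (second-generation Grubbs catalyst, CH2Cl2, 40 °C) then forms 9 with no oxidant present, and TsOH·H2O completes dehydration and tautomerisation to 10.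

Further compounds

F1 | step 6 | methoxymethyl ether of 10, (5R,8S)-1-(methoxymethoxy)-3,8-dimethyl-5-(propan-2-yl)-5,6,7,8-tetrahydronaphthalene | Cc1cc2c(c(OCOC)c1)[C@@H](C)CC[C@@H]2C(C)C
F2 | step 6 | 5-bromo methoxymethyl ether (bromine para to the ether oxygen, calamenene C5) | Brc1c(C)cc(OCOC)c2c1[C@@H](C(C)C)CC[C@@H]2C
F3 | step 6 | bis(methoxymethyl) ether of 12 | Cc1cc2c(c(OCOC)c1-c1c(C)cc(OCOC)c3c1[C@@H](C(C)C)CC[C@@H]3C)[C@@H](C)CC[C@@H]2C(C)C
F4 | step 3 | tert-butyldimethylsilyl ether of 5 | C[C@H]1CC[C@H](C(C)C)C(=O)[C@@H]1C(O[Si](C)(C)C(C)(C)C)C=C
F5 | step 3 | mono(tert-butyldimethylsilyl) ether of 7 (secondary carbinol silylated) | C[C@H]1CC[C@H](C(C)C)C(O)(CC(C)=C)[C@@H]1C(O[Si](C)(C)C(C)(C)C)C=C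
F6 | step 5 | vinyl ketone from 7, 1-[2-hydroxy-6-methyl-2-(2-methylprop-2-en-1-yl)-3-(propan-2-yl)cyclohexyl]prop-2-en-1-one | C[C@H]1CC[C@H](C(C)C)C(O)(CC(C)=C)[C@@H]1C(=O)C=C
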